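## The problem

3-alpha-Hydroxybarbatic acid (20) is a depside. Two pentasubstituted benzene rings are joined only by the aryl ester between the carbonyl carbon on C1 of ring A and O4' of ring B. There is no stereocentre and no ring fusion, so the difficulty is one of position and chemoselectivity.

Ring A carries six different groups in a fixed order: C1 CO2Ar, C2 OH, C3 CH2OH, C4 OMe, C5 H, C6 CH3. A route from a finished orcinol ring must tell O2 from O4, C3 from C5, and the one oxidized benzylic carbon on C3 from the three aryl methyl groups on C6, C3' and C6'. The ester carbonyl sits between C2-OH and C6-CH3, so the bond joining the halves is also the most hindered one, and the acid that would form it loses CO2 easily.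

- **Salicyl alcohol:** the C2-OH/C3-CH2OH pair sits on an electron-rich ring. Acid ionizes it to an ortho-quinone methide, and forcing hydrogenolysis cuts it to a methyl group.
- **Esters and acids:** the depside ester falls to alkoxides, amines and hydroxide, and the free acid on C1' decarboxylates when warmed with acid.

The feature that opens a shorter way is the sequence C2(OH)-C3(CH2O)-C4(OMe)-C5(H)-C6(CH3)-C1(C=O) of ring A. This is a resorcinol monomethyl ether with a carbon substituent between its two oxygens. That pattern is exactly what a vinylketene (supplying C2 with its oxygen, C5, C6 and C1) and a 1-methoxyalkyne (supplying C3 and C4 with their substituents) write in one operation. C1 enters as the far end of the vinylketene, so it can carry the aryl ester from the start. The hindered ester is therefore made on an open chain, before its two ortho neighbours exist.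

## Retrosynthesis

**20 back to 19.** The cuts are the O-Si bond on the C3 benzylic oxygen and the O-CH2 bond of the ester on C1'. Both masks end in silicon, so one fluoride treatment removes them. A benzyl ester would put the C3 benzylic C-O bond at risk under hydrogen. A tert-butyl ester would need acid that ionizes the salicyl alcohol. An allyl ester would not pass the palladium step. The chelated phenols O2 and O2' stay free throughout. The forward step must spare the depside ester, which its two ortho neighbours and the adjacent phenoxide favour.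

**19 back to 15 and 14 (key disconnection).** Three bonds of ring A are cut: C1-C2, C2-C3 and C4-C5.
- Cutting only the ester bond would leave every positional problem of ring A unsolved.
- The reverse orientation (ketene carbonyl as C4, alkyne oxygen on C2) would put the ester on the ketene carbon. There it would make the ketene a heterodiene, and a later O-methylation would be needed.
- In the chosen orientation the ketene oxygen becomes the free C2-OH. The alkyne brings C4-OMe and C3-CH2O already differentiated. C1 brings the complete ester to ring B.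
- The precursors are an open five-carbon acyl chain on ring B and a four-carbon alkyne, against a fully substituted ring in 19.
- The forward reaction must give one orientation in the [2+2] step, capture the ketene before it decays, and keep an E double bond.

**15 back to 10.** A ketene cannot be stored, so it is written as its ethyl alkynyl ether. The ethyl C-O bond and one ethyl C-H bond are cut, and ethylene is lost in the forward sense.
- An acid chloride with an amine would equilibrate the double bond through the dienolate.
- Light on a diazo ketone would also excite the aryl ester and the enoate.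
- A cyclobutenone with the ester on its sp3 carbon is no simpler than ring A.
- The retro-ene release is neutral and slow, and it leaves the geometry alone.

**10 back to 6 and 7.** The sp-sp2 bond between the alkyne and C(CH3) is cut. A cross-coupling with retention carries the geometry of an enol sulfonate into 10, so the geometry problem shifts to a reaction that solves it on acetoacetates. Compound 7 is purchasable.

**6 back to 5, and 5 back to 2 and 3.** First the S-O bond of the enol tosylate is cut, then the acyl-O4' bond. This is the future depside bond. Here it is formed between the one unchelated phenol of 2 and the unhindered acetylketene 4 released from 3, with no coupling reagent.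

**2 back to 1, and 14 back to 11.**
- Compound 2 is the ester of purchasable 1, formed by alkylation at the carboxyl oxygen so that the hindered carbonyl is never attacked.
- Compound 14 comes from 11 in one flask by way of acetylide 12 and alkoxide 13.
- Ring B has the same substituent pattern as ring A and could be built the same way. Since it can be bought as 1, that would only add steps.

## Roads not taken

**Alternative 1:** cut the ester bond C(=O)-O4', the most obvious plan.
- **Forward key step:** condensation of 3-formyl-2-hydroxy-4-methoxy-6-methylbenzoic acid A1 with benzyl 2,4-dihydroxy-3,6-dimethylbenzoate A2 (trifluoroacetic anhydride or DCC). This gives benzyl 4-[(3-formyl-2-hydroxy-4-methoxy-6-methylbenzoyl)oxy]-2-hydroxy-3,6-dimethylbenzoate A3. Aldehyde reduction and hydrogenolysis follow.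
- **Why the chosen plan is better:**
  - A1 must first be won from an orsellinate by selective O4-methylation, a C3 against C5 formylation, and hydrolysis of a hindered ester. All positional problems therefore remain and are solved one at a time.
  - The union takes place at the most hindered carbonyl.
  - The last step exposes the C3 benzylic C-O bond to hydrogen.
- It is the safe plan and serves below as a fallback.

**Alternative 2:** cut C1-C6 of ring A together with the ester bond, as the polyketide biosynthesis suggests.
- **Forward key step:** thermolysis of 6-(2,4-dioxopentyl)-2,2-dimethyl-4H-1,3-dioxin-4-one A4 in the presence of 2. The acylketene is trapped to give the 3,5,7-trioxooctanoate A5, and aldol aromatization gives 2-(trimethylsilyl)ethyl 4-[(2,4-dihydroxy-6-methylbenzoyl)oxy]-2-hydroxy-3,6-dimethylbenzoate A6.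
- **Why the chosen plan is better:**
  - This step also makes the ester before the ring, but it delivers C3-H and two free hydroxyls.
  - O4 must then be methylated, and C3 hydroxymethylated in competition with C5.
  - An alkoxymethyl group placed on the open chain would lie beta to two ketones and would be lost by elimination.
  - The ring and the ester are solved, but the C3/O4 pattern is not.

**Alternative 3:** cut a C-H bond of the C3 methyl group, that is, late oxidation of 2-(trimethylsilyl)ethyl 2-hydroxy-4-[(2-hydroxy-4-methoxy-3,6-dimethylbenzoyl)oxy]-3,6-dimethylbenzoate A7.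
- **Forward key step:** oxidation of the 2-hydroxy-3-methyl unit to an ortho-quinone methide and hydration, or radical bromination and hydrolysis.
- **Why the chosen plan is better:**
  - A7 has four aryl methyl groups.
  - Ring B repeats the same 2-hydroxy-3-methyl motif, so nothing in the substrate directs the oxidant to ring A.
  - The hindered esterification is still needed to reach A7.

Key step: step 6

Assumption: the SMILES holds no stereocentre, the double-bond geometries of 6, 10 and 15 to 17 vanish in ring A, and 1 is taken as purchasable.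

## Steps

Step 1
Reactants: 1 2,4-dihydroxy-3,6-dimethylbenzoic acid
Product: 2 2-(trimethylsilyl)ethyl 2,4-dihydroxy-3,6-dimethylbenzoate
Conditions: Me3SiCH2CH2OH (1.05 equiv), PPh3, DIAD, THF, 0 °C to rt
Reagents that add atoms: 2-(trimethylsilyl)ethanol, C[Si](C)(C)CCO
Why: Mitsunobu esterification; the carboxylic acid is far more acidic than either phenol and is the group alkylated by the alkoxyphosphonium ion. The new bond forms at the alcohol carbon, so the hindered, decarboxylation-prone carbonyl is never activated.

Step 2
Reactants: 2 2-(trimethylsilyl)ethyl 2,4-dihydroxy-3,6-dimethylbenzoate; 3 2,2,6-trimethyl-4H-1,3-dioxin-4-one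
Product: 5 2-(trimethylsilyl)ethyl 2-hydroxy-3,6-dimethyl-4-[(3-oxobutanoyl)oxy]benzoate, via acetylketene 4 (not isolated)
Conditions: 3 (1.1 equiv), toluene, 110 °C, acetone distilled off
Reagents that add atoms: none
Why: Retro-Diels-Alder cleavage of the dioxinone releases acetylketene, which acylates phenols under neutral conditions. O4' is the only unchelated phenol, since O2' is hydrogen-bonded to the ester and flanked by C3'-CH3, so the future depside C-O bond forms selectively with an unhindered electrophile.

Step 3
Reactants: 5 2-(trimethylsilyl)ethyl 2-hydroxy-3,6-dimethyl-4-[(3-oxobutanoyl)oxy]benzoate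
Product: 6 2-(trimethylsilyl)ethyl 2-hydroxy-3,6-dimethyl-4-{[(2E)-3-(tosyloxy)but-2-enoyl]oxy}benzoate
Conditions: TsCl, N-methylimidazole, Et3N, CH2Cl2, 0 °C
Reagents that add atoms: 4-toluenesulfonyl chloride, Cc1ccc(cc1)S(=O)(=O)Cl
Why: Stereoselective enol tosylation of an acetoacetate; the non-chelated ammonium enolate is sulfonylated on oxygen by the N-tosylimidazolium salt in the form that holds the sulfonate trans to the ester (E). The keto ester is much more reactive than the chelated, doubly flanked O2'-H.

Step 4
Reactants: 6 2-(trimethylsilyl)ethyl 2-hydroxy-3,6-dimethyl-4-{[(2E)-3-(tosyloxy)but-2-enoyl]oxy}benzoate; 7 ethoxyacetylene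
Product: 10 2-(trimethylsilyl)ethyl 4-{[(2E)-5-ethoxy-3-methylpent-2-en-4-ynoyl]oxy}-2-hydroxy-3,6-dimethylbenzoate, via lithium ethoxyacetylide 8 (not isolated), via ethoxyethynylzinc chloride 9 (not isolated)
Conditions: 7 (2.5 equiv), n-BuLi, THF, -78 °C; ZnCl2, to 0 °C; 6, PdCl2(dppf) (5 mol %), THF, rt to 40 °C; pH 7 buffer; Et3N-deactivated silica
Reagents that add atoms: none
Why: Negishi coupling; zerovalent palladium inserts into the acceptor-activated C-OTs bond with retention, and the alkynylzinc reagent spares both esters. One equivalent of 9 is spent on the free phenol, which returns on work-up, and the temperature stays far below that of the retro-ene reaction.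

Step 5
Reactants: 11 2-chloro-1,1-dimethoxyethane
Product: 14 tert-butyl[(3-methoxyprop-2-yn-1-yl)oxy]dimethylsilane, via lithium methoxyacetylide 12 (not isolated), via lithium 3-methoxyprop-2-yn-1-olate 13 (not isolated)
Conditions: Et2NH, n-BuLi (3.1 equiv each), THF, -78 to 0 °C; (CH2O)n, -78 °C to rt; TBSCl (2.2 equiv), DMAP (cat.), rt
Reagents that add atoms: paraformaldehyde (as formaldehyde), C=O; tert-butyldimethylsilyl chloride, CC(C)(C)[Si](C)(C)Cl
Why: Base-induced loss of methanol and HCl from the chloroacetal, then deprotonation, is the standard entry to alkoxyacetylides, and formaldehyde addition is the standard hydroxymethylation of an acetylide. Silylating the alkoxide in the same flask avoids isolating the acid-labile propargylic alcohol, and the second equivalent of TBSCl takes up the methoxide.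

Step 6
Reactants: 10 2-(trimethylsilyl)ethyl 4-{[(2E)-5-ethoxy-3-methylpent-2-en-4-ynoyl]oxy}-2-hydroxy-3,6-dimethylbenzoate; 14 tert-butyl[(3-methoxyprop-2-yn-1-yl)oxy]dimethylsilane
Product: 19 2-(trimethylsilyl)ethyl 4-{[3-({[tert-butyl(dimethyl)silyl]oxy}methyl)-2-hydroxy-4-methoxy-6-methylbenzoyl]oxy}-2-hydroxy-3,6-dimethylbenzoate, via vinylketene 15 (not isolated), via 4-alkenylcyclobutenone 16 (not isolated), via dienylketene 17 (not isolated), via cyclohexadienone 18 (not isolated)
Conditions: 14 (3 equiv), toluene, 120 °C, sealed base-washed vessel; 10 added slowly by syringe pump, then held at 120 °C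
Reagents that add atoms: none
Why: Proposed new method: the closest known reaction type is the Danheiser benzannulation of a vinylketene (there set free from a cyclobutenone or an unsaturated diazo ketone) with a 1-alkoxyalkyne, and what is new is that an ester-bearing vinylketene is set free by the known thermal retro-ene loss of ethylene from a 1-ethoxyalkyne, without base or light. At 120 °C a methyl hydrogen of the ethoxy group of 10 passes through a six-membered transition state to the alkyne carbon next to C(CH3), ethylene leaves, and 15 forms slowly, at low concentration and with its E double bond untouched. The electrophilic carbonyl carbon of 15 is attacked by the alkyne carbon of 14 that is beta to OMe and bears CH2OTBS, and this polarity-matched [2+2] cycloaddition closes the four-membered ring of 16 and makes bonds C2-C3 and C4-C5 of ring A in the only orientation both partners allow. Reversible 4π electrocyclic opening of 16 breaks the old C2-C5 bond to give 17, the isomer of 17 that holds ketene and alkenyl group cis on the central double bond closes ring A by a thermal disrotatory 6π electrocyclization (bond C1-C2) to 18, and 18 enolizes at once because its C1-H lies between a ketone and an ester and aromaticity is gained. The sp3 carbons of 16 and 18 are transient and are erased on the way, so the step sets no stereocentre. The step needs regioselectivity, secured by the donor oxygen of 14 and the polarity of the ketene, so that OH lands on C2, CH2OTBS on C3 and OMe on C4 with no later O-methylation and no C3 against C5 choice. It needs the E geometry of 10, which places the ester outside in the electrocyclization and holds its carbonyl oxygen away from the ketene carbon, so that oxa-electrocyclization to a pyranone cannot compete. It needs capture of 15 by 14 ahead of all other partners, secured by the excess of 14, the slow release of 15, the acceptor-drained and poorly nucleophilic alkyne of 10, the lack of a beta hydrogen in the methoxy group of 14 (no retro-ene reaction of its own) and the hydrogen-bonded, doubly flanked phenols of 10 and 19.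

Step 7
Reactants: 19 2-(trimethylsilyl)ethyl 4-{[3-({[tert-butyl(dimethyl)silyl]oxy}methyl)-2-hydroxy-4-methoxy-6-methylbenzoyl]oxy}-2-hydroxy-3,6-dimethylbenzoate
Product: 20 3-alpha-hydroxybarbatic acid, 4-{[2-hydroxy-3-(hydroxymethyl)-4-methoxy-6-methylbenzoyl]oxy}-2-hydroxy-3,6-dimethylbenzoic acid
Conditions: TBAF (5 equiv), THF, 0 °C to rt; then cold dilute HCl to pH 3
Reagents that add atoms: none
Why: Fluoride-induced desilylation of the TBS ether and fragmentation of the 2-(trimethylsilyl)ethyl ester (attack at silicon, loss of ethylene), both remote from any carbonyl. The depside carbonyl is shielded by two ortho groups and deactivated by the neighbouring phenoxide. No hydrogen and no strong or warm acid touches the salicyl alcohol or the ring B acid.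

## Compound list

1 | 2,4-dihydroxy-3,6-dimethylbenzoic acid | Cc1cc(O)c(C)c(O)c1C(=O)O | starting material
2 | 2-(trimethylsilyl)ethyl 2,4-dihydroxy-3,6-dimethylbenzoate | Cc1cc(O)c(C)c(O)c1C(=O)OCC[Si](C)(C)C | intermediate
3 | 2,2,6-trimethyl-4H-1,3-dioxin-4-one | CC1=CC(=O)OC(C)(C)O1 | starting material
4 | acetylketene (3-oxobut-1-en-1-one) | CC(=O)C=C=O | intermediate
5 | 2-(trimethylsilyl)ethyl 2-hydroxy-3,6-dimethyl-4-[(3-oxobutanoyl)oxy]benzoate | CC(=O)CC(=O)Oc1cc(C)c(C(=O)OCC[Si](C)(C)C)c(O)c1C | intermediate
6 | 2-(trimethylsilyl)ethyl 2-hydroxy-3,6-dimethyl-4-{[(2E)-3-(tosyloxy)but-2-enoyl]oxy}benzoate | C/C(OS(=O)(=O)c1ccc(C)cc1)=C\C(=O)Oc1cc(C)c(C(=O)OCC[Si](C)(C)C)c(O)c1C | intermediate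
7 | ethoxyacetylene | CCOC#C | starting material
8 | lithium ethoxyacetylide | CCOC#C[Li] | intermediate
9 | ethoxyethynylzinc chloride | CCOC#C[Zn]Cl | intermediate
10 | 2-(trimethylsilyl)ethyl 4-{[(2E)-5-ethoxy-3-methylpent-2-en-4-ynoyl]oxy}-2-hydroxy-3,6-dimethylbenzoate | CCOC#C/C(C)=C/C(=O)Oc1cc(C)c(C(=O)OCC[Si](C)(C)C)c(O)c1C | intermediate
11 | 2-chloro-1,1-dimethoxyethane | COC(CCl)OC | starting material
12 | lithium methoxyacetylide | COC#C[Li] | intermediate
13 | lithium 3-methoxyprop-2-yn-1-olate | COC#CCO[Li] | intermediate
14 | tert-butyl[(3-methoxyprop-2-yn-1-yl)oxy]dimethylsilane | COC#CCO[Si](C)(C)C(C)(C)C | intermediate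
15 | vinylketene, 2-(trimethylsilyl)ethyl 2-hydroxy-3,6-dimethyl-4-{[(2E)-3-methyl-5-oxopenta-2,4-dienoyl]oxy}benzoate | O=C=C/C(C)=C/C(=O)Oc1cc(C)c(C(=O)OCC[Si](C)(C)C)c(O)c1C | intermediate
16 | cyclobutenone (racemic), 2-(trimethylsilyl)ethyl 4-{[(2E)-3-[3-({[tert-butyl(dimethyl)silyl]oxy}methyl)-2-methoxy-4-oxocyclobut-2-en-1-yl]but-2-enoyl]oxy}-2-hydroxy-3,6-dimethylbenzoate | COC1=C(CO[Si](C)(C)C(C)(C)C)C(=O)C1/C(C)=C/C(=O)Oc1cc(C)c(C(=O)OCC[Si](C)(C)C)c(O)c1C | intermediate
17 | dienylketene, 2-(trimethylsilyl)ethyl 4-{[(2E,4E)-6-({[tert-butyl(dimethyl)silyl]oxy}methyl)-5-methoxy-3-methyl-7-oxohepta-2,4,6-trienoyl]oxy}-2-hydroxy-3,6-dimethylbenzoate | O=C=C(CO[Si](C)(C)C(C)(C)C)/C(OC)=C\C(C)=C\C(=O)Oc1cc(C)c(C(=O)OCC[Si](C)(C)C)c(O)c1C | intermediate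
18 | cyclohexadienone (racemic), 2-(trimethylsilyl)ethyl 4-{[3-({[tert-butyl(dimethyl)silyl]oxy}methyl)-4-methoxy-6-methyl-2-oxocyclohexa-3,5-diene-1-carbonyl]oxy}-2-hydroxy-3,6-dimethylbenzoate | COC1=C(CO[Si](C)(C)C(C)(C)C)C(=O)C(C(=O)Oc2cc(C)c(C(=O)OCC[Si](C)(C)C)c(O)c2C)C(C)=C1 | intermediate
19 | 2-(trimethylsilyl)ethyl 4-{[3-({[tert-butyl(dimethyl)silyl]oxy}methyl)-2-hydroxy-4-methoxy-6-methylbenzoyl]oxy}-2-hydroxy-3,6-dimethylbenzoate | COc1cc(C)c(C(=O)Oc2cc(C)c(C(=O)OCC[Si](C)(C)C)c(O)c2C)c(O)c1CO[Si](C)(C)C(C)(C)C | intermediate
20 | 3-alpha-hydroxybarbatic acid | COc1cc(C)c(C(=O)Oc2cc(C)c(C(=O)O)c(O)c2C)c(O)c1CO | target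

## Step count and least certain steps

Total step count: 7. Longest linear sequence: 6 (steps 1, 2, 3, 4, 6, 7). Step 5 is the side branch.

**Step 6 (key step, proposed new method).**
- **What may go wrong:**
  - The ketene may be lost by self-addition or by acylation of a phenol before the alkyne captures it.
  - The retro-ene reaction may demand a temperature at which the methoxyalkyne degrades.
  - The sequence may stall at the four-membered ring.
- **Fallback:** known chemistry only; it sets out from 2 and returns at 20.
  - Rieche formylation (Cl2CHOMe, TiCl4, CH2Cl2) of purchased methyl 2-hydroxy-4-methoxy-6-methylbenzoate, ortho to the titanium-bound phenol, gives methyl 3-formyl-2-hydroxy-4-methoxy-6-methylbenzoate F1.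
  - Cold concentrated H2SO4 hydrolyses the hindered ester to 3-formyl-2-hydroxy-4-methoxy-6-methylbenzoic acid F2.
  - Trifluoroacetic anhydride in toluene joins F2 to O4' of 2, giving 2-(trimethylsilyl)ethyl 4-[(3-formyl-2-hydroxy-4-methoxy-6-methylbenzoyl)oxy]-2-hydroxy-3,6-dimethylbenzoate F3.
  - TBAF frees 4-[(3-formyl-2-hydroxy-4-methoxy-6-methylbenzoyl)oxy]-2-hydroxy-3,6-dimethylbenzoic acid F4.
  - NaBH4 in THF and aqueous NaHCO3 at 0 °C reduces the aldehyde to 20.

**Step 4.**
- **What may go wrong:**
  - The alkynyl ether may be hydrated or protonated during coupling or on silica.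
  - Oxidative addition into the C-OTs bond may be sluggish.
  - Geometry may be lost by addition-elimination at the beta carbon.
- **Fallback:** it sets out from 2 and returns at 10, replacing cross-coupling by a C-H addition.
  - DCC and catalytic DMAP with purchased but-2-ynoic acid give 2-(trimethylsilyl)ethyl 4-(but-2-ynoyloxy)-2-hydroxy-3,6-dimethylbenzoate F5.
  - Pd(OAc)2 with tris(2,6-dimethoxyphenyl)phosphine then catalyses the syn addition of the C-H bond of 7 across the alkynoate, with the alkynyl group going to the beta carbon.
  - This gives 10 with the same geometry, and with neither a leaving group nor an organometallic reagent.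

**Step 3.**
- **What may go wrong:**
  - The E selectivity may erode.
  - The chelated phenol may be sulfonylated competitively.
  - The amine may cleave the aryl keto ester by ketene elimination.
- **Fallback:** it sets out from 2 and returns at 10, and the geometry is bought rather than made.
  - DCC esterification of 2 with purchased (E)-3-chlorobut-2-enoic acid gives 2-(trimethylsilyl)ethyl 4-{[(2E)-3-chlorobut-2-enoyl]oxy}-2-hydroxy-3,6-dimethylbenzoate F6.
  - F6 takes the place of 6 in the coupling with 9 (Pd2(dba)3, XPhos, THF).

**Step 7.**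
- **What may go wrong:**
  - Cleavage of the chelated ester may be slow and call for forcing.
  - Under forcing, basic fluoride or adventitious hydroxide may attack the depside ester.
  - The phenoxide may expel the benzylic oxygen and oligomerize through a quinone methide.
- **Fallback:** it sets out from 19 and returns at 20, holding the salicyl alcohol in a ring while the acid is freed.
  - HF·pyridine in THF removes only the silyl ether, giving 2-(trimethylsilyl)ethyl 4-{[2-hydroxy-3-(hydroxymethyl)-4-methoxy-6-methylbenzoyl]oxy}-2-hydroxy-3,6-dimethylbenzoate F7.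
  - 2,2-Dimethoxypropane and PPTS tie O2 and the benzylic oxygen together, giving 2-(trimethylsilyl)ethyl 2-hydroxy-4-[(5-methoxy-2,2,7-trimethyl-4H-1,3-benzodioxine-8-carbonyl)oxy]-3,6-dimethylbenzoate F8.
  - TBAF gives 2-hydroxy-4-[(5-methoxy-2,2,7-trimethyl-4H-1,3-benzodioxine-8-carbonyl)oxy]-3,6-dimethylbenzoic acid F9.
  - Aqueous acetic acid at room temperature opens the acetonide to 20.

## Further compounds

F1 | step 6 | methyl 3-formyl-2-hydroxy-4-methoxy-6-methylbenzoate | COC(=O)c1c(C)cc(OC)c(C=O)c1O
F2 | step 6 | 3-formyl-2-hydroxy-4-methoxy-6-methylbenzoic acid | COc1cc(C)c(C(=O)O)c(O)c1C=O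
F3 | step 6 | 2-(trimethylsilyl)ethyl 4-[(3-formyl-2-hydroxy-4-methoxy-6-methylbenzoyl)oxy]-2-hydroxy-3,6-dimethylbenzoate | COc1cc(C)c(C(=O)Oc2cc(C)c(C(=O)OCC[Si](C)(C)C)c(O)c2C)c(O)c1C=O
F4 | step 6 | 4-[(3-formyl-2-hydroxy-4-methoxy-6-methylbenzoyl)oxy]-2-hydroxy-3,6-dimethylbenzoic acid | COc1cc(C)c(C(=O)Oc2cc(C)c(C(=O)O)c(O)c2C)c(O)c1C=O
F5 | step 4 | 2-(trimethylsilyl)ethyl 4-(but-2-ynoyloxy)-2-hydroxy-3,6-dimethylbenzoate | CC#CC(=O)Oc1cc(C)c(C(=O)OCC[Si](C)(C)C)c(O)c1C
F6 | step 3 | 2-(trimethylsilyl)ethyl 4-{[(2E)-3-chlorobut-2-enoyl]oxy}-2-hydroxy-3,6-dimethylbenzoate | C/C(Cl)=C\C(=O)Oc1cc(C)c(C(=O)OCC[Si](C)(C)C)c(O)c1C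
F7 | step 7 | 2-(trimethylsilyl)ethyl 4-{[2-hydroxy-3-(hydroxymethyl)-4-methoxy-6-methylbenzoyl]oxy}-2-hydroxy-3,6-dimethylbenzoate | COc1cc(C)c(C(=O)Oc2cc(C)c(C(=O)OCC[Si](C)(C)C)c(O)c2C)c(O)c1CO
F8 | step 7 | 2-(trimethylsilyl)ethyl 2-hydroxy-4-[(5-methoxy-2,2,7-trimethyl-4H-1,3-benzodioxine-8-carbonyl)oxy]-3,6-dimethylbenzoate | COc1cc(C)c(C(=O)Oc3cc(C)c(C(=O)OCC[Si](C)(C)C)c(O)c3C)c2OC(C)(C)OCc12
F9 | step 7 | 2-hydroxy-4-[(5-methoxy-2,2,7-trimethyl-4H-1,3-benzodioxine-8-carbonyl)oxy]-3,6-dimethylbenzoic acid | COc1cc(C)c(C(=O)Oc3cc(C)c(C(=O)O)c(O)c3C)c2OC(C)(C)OCc12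
A1 | alternative 1 | 3-formyl-2-hydroxy-4-methoxy-6-methylbenzoic acid | COc1cc(C)c(C(=O)O)c(O)c1C=O
A2 | alternative 1 | benzyl 2,4-dihydroxy-3,6-dimethylbenzoate | Cc1cc(O)c(C)c(O)c1C(=O)OCc1ccccc1
A3 | alternative 1 | benzyl 4-[(3-formyl-2-hydroxy-4-methoxy-6-methylbenzoyl)oxy]-2-hydroxy-3,6-dimethylbenzoate | COc1cc(C)c(C(=O)Oc2cc(C)c(C(=O)OCc3ccccc3)c(O)c2C)c(O)c1C=O
A4 | alternative 2 | 6-(2,4-dioxopentyl)-2,2-dimethyl-4H-1,3-dioxin-4-one | CC(=O)CC(=O)CC1=CC(=O)OC(C)(C)O1
A5 | alternative 2 | 2-(trimethylsilyl)ethyl 2-hydroxy-3,6-dimethyl-4-[(3,5,7-trioxooctanoyl)oxy]benzoate | CC(=O)CC(=O)CC(=O)CC(=O)Oc1cc(C)c(C(=O)OCC[Si](C)(C)C)c(O)c1C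
A6 | alternative 2 | 2-(trimethylsilyl)ethyl 4-[(2,4-dihydroxy-6-methylbenzoyl)oxy]-2-hydroxy-3,6-dimethylbenzoate | Cc1cc(O)cc(O)c1C(=O)Oc1cc(C)c(C(=O)OCC[Si](C)(C)C)c(O)c1C
A7 | alternative 3 | 2-(trimethylsilyl)ethyl 2-hydroxy-4-[(2-hydroxy-4-methoxy-3,6-dimethylbenzoyl)oxy]-3,6-dimethylbenzoate | COc1cc(C)c(C(=O)Oc2cc(C)c(C(=O)OCC[Si](C)(C)C)c(O)c2C)c(O)c1C
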